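Assumption: carotenoid numbering is used throughout. The triol half carries C1–C15, C19 and C20, and the enyne half carries primed numbers. C12', C13' and C20' are absent, so C11' is bonded to C14'. The SMILES is read as the (3S,5R,6R,3'R) isomer with an all-E chain and Z-C11=C12. The two enzymes of step 1 are taken as purchasable preparations.

## Structural features

- **Skeleton.** The target is a C37 trinor-carotenoid. A 3'R-hydroxy-trimethylcyclohexene (C1'–C6') is joined through C7'≡C8' and the all-E chain C9'=C10'–C11'=C14'–C15'=C15–C14=C13 to the exocyclic Z-C12=C11 bond of a butenolide (ring O–C19–C9–C10–C11). C9 of that ring carries a cyclohexane-3,5,6-triol (C1–C6) through E-C7=C8.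
- **Stereocentres.** C5 and C6 are adjacent, fully substituted carbinols forming a trans-diol. C3 is 1,3 to C5 and 1,4 to C6. O3 and O6 lie on one ring face, and O5 and C7 lie on the other. C3' is remote but has the same spatial sense as C3.
- **Fragile groups.** These are the tertiary allylic C6–OH (ionisation), the enol lactone (nucleophiles, Z/E drift), the C9'=C10' bond next to the alkyne (easy E/Z equilibration), and the polyene as a whole (light, acid, oxygen).
- **First difficulty.** C9 is a cross-conjugated junction bonded to C8, C10 and C19, and the enol-lactone carbon C11 has to be made with defined geometry while two large halves are joined.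
- **Second difficulty.** The trans ditertiary diol C5/C6 sits between the quaternary C1 and the chain.
- **Feature used by the key step.** C9 is both α to the C19 carboxyl and allylic to C7=C8, so it is doubly activated as a CH2. C10 is the only CH of the ring, so it can be an aldehyde carbon. The enol ester C11=C12 is a masked triple bond. The geometry of C9=C10 is dictated by the ring once O–C11 is closed.
- **Secondary features.** With C11≡C12 in place, the segment C7'–C11 is C2h-symmetric about the C14'–C15' bond, so one C6 enynol can serve twice. The two rings share skeleton and C3 configuration, so one enol triflate can serve twice.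

## Logic of the disconnections

**27 back to 24 (through 26 and 25).**
- Cut: the π-bond C9=C10. Water is put back with OH on C10, after O3 and O3' have been masked.
- Reason: the endocyclic alkene needs no stereocontrol, because the ring allows only one geometry.
- Gain: C9 and C10 become sp3, which opens carbonyl chemistry inside the ring.
- Demand: the forward elimination must touch only the C10 hydroxyl. This holds because O3 and O3' are silylated and O5 and O6 are hindered tertiary hydroxyls.

**24 back to 22 + 13 (through 23), the key disconnection.**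
- Cut: O–C11 and C9–C10.
- Reason: this cut goes through the heterocycle at the one ring bond that cross-coupling logic never addresses. It turns the C9 junction into a plain CH2 and C11=C12 into an alkyne.
- Gain: a C37 lactone falls into a C13 acid and a C24 aldehyde. Neither carries a stereodefined halide or metal at the junction.
- Demand: α-selective 1,2-addition, then 5-exo rather than 6-endo closure with anti addition.
- One-sentence test: the dienediolate of 22 adds through C9 to the aldehyde C10 of 13, and the resulting 4-alkynoic acid is lactonised 5-exo-dig. That sentence does not describe a coupling on a preformed or planar butenolide precursor.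

**13 back to 12.**
- Cut: C10–C11.
- Reason: C10 is a single carbon at the aldehyde level on an sp carbon.
- Gain: the sensitive ynal exists for one step only.
- Demand: clean metalation of the terminal alkyne in the presence of the polyene.

**12 back to 9 + 11.**
- Cut: the single bond C14'–C15', the centre of the latent symmetry.
- Reason: an sp2–sp2 coupling is stereospecific, and no equilibrating conditions reach the labile C9'=C10' and C13=C14 bonds.
- Gain: two dienyl halves of similar make.
- Demand: a mild coupling that tolerates a free terminal alkyne.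

**9 back to 7 (through 8), and 11 back to 6 (through 10).**
- Cut: C11'=C14' and C15=C15'.
- Reason: both are E-disubstituted alkenes next to an enal carbon, and each needs one extra carbon that bears the coupling handle.
- Gain: both halves fall back to the same C6 unit.
- Demand: E-selective one-carbon olefination.

**7 back to 5 + 6.**
- Cut: C6'–C7'.
- Reason: 6 already holds C7'–C11' and C19' with the E-C9'=C10' bond.
- Gain: a C15 unit in one step.
- Demand: coupling at a hindered tetrasubstituted enol triflate.

**22 back to 20 (through 21).**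
- Cut: C8–C9.
- Reason: C9 and C19 form an acetate unit.
- Gain: the side chain shrinks to a two-carbon vinyl handle.
- Demand: retention of the E geometry and no drift of C7=C8 into conjugation.

**20 back to 18 (through 19).**
- Cut: C8–I and C7–H, a retro-hydrometalation.
- Reason: the E alkene comes from syn addition to a terminal alkyne.
- Gain: the alkyne is needed as a control element in the next cut.
- Demand: distal regioselectivity, which the bulk at C6 should enforce.

**18 back to 15 (through 17 and 16).**
- Cut: C5–O and C6–O.
- Reason: O6 is cis to O3, so it can be delivered by O3. O5 is then brought in with inversion at C5.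
- Gain: three stereocentres reduce to one.
- Demand: syn-selective epoxidation and opening at C5 only. The ethynyl group at C6 (cation-destabilising) and the trans-diaxial rule both point that way.

**15 back to 5 (through 14).**
- Cut: C6–C7.
- Gain: both rings come from one compound.
- Demand: the same hindered coupling as in the cut of 7.

**5 back to 1 (through 4, 3 and 2).**
- Cut: C6–O(Tf), and the two C–H bonds added to the ene-dione.
- Reason: the ketone can enolise in one direction only, and only the carbinol centre has to survive.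
- Gain: an achiral bulk chemical.
- Demand: one enantioselective reduction sequence.

## Other disconnections considered

**Alternative 1** (the first that comes to mind):
- Cut: the two sp2–sp2 single bonds C8–C9 and C12–C13 that flank the heterocycle.
- Forward key step: two successive Stille couplings on the dihalide linchpin A1. The first is at the iodomethylidene carbon with the polyenylstannane A2. The second is at C9–Br with 19.
- Ground for preferring the chosen plan:
  - The ring has to be made separately, so the couplings settle none of its difficulty.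
  - A2 needs a stereodefined trisubstituted C13 stannane next to the labile part of the chain.
  - Two carbon–halogen bonds of one small electrophile must be told apart.
  - Two stoichiometric tin reagents are carried to the end.

**Alternative 2:**
- Cut: C10–C11 and O–C11.
- Forward key step: Pd/Cu coupling of 12 with the (Z)-β-iodo acid A3 and lactonisation in the same flask.
- Ground for preferring the chosen plan:
  - A3 demands a stereodefined trisubstituted iodoalkene at the crowded C9 junction, which costs several more steps than 22.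
  - The planar 2-en-4-ynoic acid formed has a real 6-endo option, since a donor-substituted C12 favours pyranone formation.
  - In the chosen plan the sp3 tether and the propargylic C–O bond bias the closure towards 5-exo.

**Alternative 3:**
- Cut: C11=C12.
- Forward key step: vinylogous aldol condensation of the α-dienyl butenolide A4, through its 2-silyloxyfuran, with the C22 polyenal A5, followed by elimination.
- Ground for preferring the chosen plan:
  - This is the textbook cut of a γ-ylidenebutenolide.
  - The Z geometry would rest on an elimination, not on a stereospecific anti addition.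
  - The Lewis acid needed threatens the tertiary allylic C6–O bond.
  - The silyloxyfuran bearing a dienyl arm is an electron-rich triene prone to self-reaction.
  - A5 cannot use the second copy of 6.

Key step: step 19

## Steps

Step 1
Reactants: 1 ketoisophorone (2,6,6-trimethylcyclohex-2-ene-1,4-dione)
Product: 3 (4R,6R)-4-hydroxy-2,2,6-trimethylcyclohexan-1-one, via (6R)-levodione 2 (not isolated)
Conditions: ene-reductase (Old Yellow Enzyme class), NADP+ (cat.), D-glucose, glucose dehydrogenase, phosphate buffer pH 7, 30 °C; then levodione reductase (short-chain alcohol dehydrogenase), same pot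
Reagents that add atoms: none
Why: The flavin enzyme reduces the activated C=C bond by trans addition of hydride and proton and sets the transient methyl centre; the dehydrogenase, added only after 1 is consumed so that it cannot reduce 1 itself, then reduces the unhindered carbonyl and sets the carbinol centre (C3 and C3' of 27) from which all other stereocentres are relayed. Known two-enzyme reduction cascade with cofactor recycling.

Step 2
Reactants: 3 (4R,6R)-4-hydroxy-2,2,6-trimethylcyclohexan-1-one
Product: 4 (4R,6R)-4-(tert-butyldimethylsilyloxy)-2,2,6-trimethylcyclohexan-1-one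
Conditions: TBSCl, imidazole, DMF, rt
Reagents that add atoms: tert-butyldimethylsilyl chloride, CC(C)(C)[Si](C)(C)Cl
Why: Standard silylation of a secondary alcohol; it removes the acidic proton before enolate chemistry and touches no stereocentre.

Step 3
Reactants: 4 (4R,6R)-4-(tert-butyldimethylsilyloxy)-2,2,6-trimethylcyclohexan-1-one
Product: 5 (4R)-4-(tert-butyldimethylsilyloxy)-2,6,6-trimethylcyclohex-1-en-1-yl trifluoromethanesulfonate
Conditions: LDA, THF, -78 to 0 °C; PhNTf2, -78 °C to rt
Reagents that add atoms: N-phenylbis(trifluoromethanesulfonimide), O=S(=O)(N(c1ccccc1)S(=O)(=O)C(F)(F)F)C(F)(F)F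
Why: One α-carbon is quaternary, so the ketone can enolise only towards the methyl-bearing carbon and O-triflation of the enolate should give a single tetrasubstituted enol triflate. The methyl stereocentre is erased on purpose and the carbinol centre is untouched.

Step 4
Reactants: 5 (4R)-4-(tert-butyldimethylsilyloxy)-2,6,6-trimethylcyclohex-1-en-1-yl trifluoromethanesulfonate; 6 (2E)-3-methylpent-2-en-4-yn-1-ol
Product: 7 (2E)-5-[(4R)-4-(tert-butyldimethylsilyloxy)-2,6,6-trimethylcyclohex-1-en-1-yl]-3-methylpent-2-en-4-yn-1-ol
Conditions: PdCl2(PPh3)2 (cat.), CuI (cat.), Et3N, DMF, 40 °C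
Reagents that add atoms: none
Why: Sonogashira coupling of an enol triflate with a terminal alkyne forms C6'-C7'. The slim copper acetylide copes with the hindered triflate, and the E-C9'=C10' bond is bought with 6 and is not touched.

Step 5
Reactants: 7 (2E)-5-[(4R)-4-(tert-butyldimethylsilyloxy)-2,6,6-trimethylcyclohex-1-en-1-yl]-3-methylpent-2-en-4-yn-1-ol
Product: 8 (2E)-5-[(4R)-4-(tert-butyldimethylsilyloxy)-2,6,6-trimethylcyclohex-1-en-1-yl]-3-methylpent-2-en-4-ynal
Conditions: MnO2, CH2Cl2, rt
Reagents that add atoms: none
Why: Selective heterogeneous oxidation of a primary allylic alcohol under neutral conditions, which should leave the silyl ether and the alkene geometry intact.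

Step 6
Reactants: 8 (2E)-5-[(4R)-4-(tert-butyldimethylsilyloxy)-2,6,6-trimethylcyclohex-1-en-1-yl]-3-methylpent-2-en-4-ynal
Product: 9 tert-butyl({(1R)-4-[(3E,5E)-6-iodo-3-methylhexa-3,5-dien-1-yn-1-yl]-3,5,5-trimethylcyclohex-3-en-1-yl}oxy)dimethylsilane
Conditions: CrCl2, CHI3, THF-dioxane, 0 °C
Reagents that add atoms: iodoform, IC(I)I
Why: Takai olefination; the gem-dichromium reagent adds to the aldehyde and anti-periplanar elimination should give mainly the E iodide (C11'=C14', with C14' from iodoform). Chromium(II) tolerates the enyne and the silyl ether.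

Step 7
Reactants: 6 (2E)-3-methylpent-2-en-4-yn-1-ol
Product: 10 (2E)-3-methylpent-2-en-4-ynal
Conditions: MnO2, CH2Cl2, rt
Reagents that add atoms: none
Why: The same neutral allylic oxidation as in step 5, on the second copy of the C6 unit (here C11-C15 and C20).

Step 8
Reactants: 10 (2E)-3-methylpent-2-en-4-ynal
Product: 11 2-[(1E,3E)-4-methylhexa-1,3-dien-5-yn-1-yl]-4,4,5,5-tetramethyl-1,3,2-dioxaborolane
Conditions: CrCl2, LiI, Cl2CHB(pin), THF, rt
Reagents that add atoms: 2-(dichloromethyl)-4,4,5,5-tetramethyl-1,3,2-dioxaborolane, ClC(Cl)B1OC(C)(C)C(C)(C)O1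
Why: Boron variant of the Takai olefination; the bulky boryl group should make the E selectivity at C15=C15' high. The terminal alkyne is inert to chromium(II).

Step 9
Reactants: 9 tert-butyl({(1R)-4-[(3E,5E)-6-iodo-3-methylhexa-3,5-dien-1-yn-1-yl]-3,5,5-trimethylcyclohex-3-en-1-yl}oxy)dimethylsilane; 11 2-[(1E,3E)-4-methylhexa-1,3-dien-5-yn-1-yl]-4,4,5,5-tetramethyl-1,3,2-dioxaborolane
Product: 12 tert-butyl({(1R)-4-[(3E,5E,7E,9E)-3,10-dimethyldodeca-3,5,7,9-tetraene-1,11-diyn-1-yl]-3,5,5-trimethylcyclohex-3-en-1-yl}oxy)dimethylsilane
Conditions: Pd(PPh3)4 (cat.), aq K3PO4, THF, rt, degassed, dark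
Reagents that add atoms: none
Why: Suzuki coupling of an alkenyl iodide with an alkenylboronate forms C14'-C15' with retention at both partners, so the tetraene is all-E without any equilibration. Without copper and amine the free alkyne should stay a spectator.

Step 10
Reactants: 12 tert-butyl({(1R)-4-[(3E,5E,7E,9E)-3,10-dimethyldodeca-3,5,7,9-tetraene-1,11-diyn-1-yl]-3,5,5-trimethylcyclohex-3-en-1-yl}oxy)dimethylsilane
Product: 13 (4E,6E,8E,10E)-13-[(4R)-4-(tert-butyldimethylsilyloxy)-2,6,6-trimethylcyclohex-1-en-1-yl]-4,11-dimethyltrideca-4,6,8,10-tetraene-2,12-diynal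
Conditions: n-BuLi, THF, -78 °C; DMF; poured into aq KH2PO4
Reagents that add atoms: N,N-dimethylformamide, CN(C)C=O
Why: Deprotonation of the only acidic C-H is much faster than any addition to the polyene at -78 °C. Formylation of the lithium acetylide, with buffered collapse of the hemiaminal, is the standard route to ynals and adds C10.

Step 11
Reactants: 5 (4R)-4-(tert-butyldimethylsilyloxy)-2,6,6-trimethylcyclohex-1-en-1-yl trifluoromethanesulfonate
Product: 14 tert-butyldimethyl({(1R)-3,5,5-trimethyl-4-[(trimethylsilyl)ethynyl]cyclohex-3-en-1-yl}oxy)silane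
Conditions: trimethylsilylacetylene, PdCl2(PPh3)2 (cat.), CuI (cat.), Et3N, DMF, 40 °C
Reagents that add atoms: trimethylsilylacetylene, C#C[Si](C)(C)C
Why: The same Sonogashira coupling as in step 4 forms C6-C7 and brings in C7 and C8; the silyl cap prevents double coupling.

Step 12
Reactants: 14 tert-butyldimethyl({(1R)-3,5,5-trimethyl-4-[(trimethylsilyl)ethynyl]cyclohex-3-en-1-yl}oxy)silane
Product: 15 (1R)-4-ethynyl-3,5,5-trimethylcyclohex-3-en-1-ol
Conditions: TBAF, THF, rt
Reagents that add atoms: none
Why: Fluoride cleaves both the C-Si and the O-Si bond in one operation and frees the hydroxyl that has to direct step 13.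

Step 13
Reactants: 15 (1R)-4-ethynyl-3,5,5-trimethylcyclohex-3-en-1-ol
Product: 16 (1S,4S,6S)-1-ethynyl-2,2,6-trimethyl-7-oxabicyclo[4.1.0]heptan-4-ol (5,6-epoxide cis to the 3-hydroxyl)
Conditions: VO(acac)2 (cat.), t-BuOOH, CH2Cl2, 0 °C to rt
Reagents that add atoms: tert-butyl hydroperoxide, CC(C)(C)OO
Why: Hydroxyl-directed vanadium epoxidation of a homoallylic cyclohexenol; the peroxide bound to the vanadate ester of the pseudo-axial O3 reaches only the face that carries O3. C5 and C6 are therefore set together from C3 in one event (the C6-O bond is already the final one), and the alkyne is inert.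

Step 14
Reactants: 16 (1S,4S,6S)-1-ethynyl-2,2,6-trimethyl-7-oxabicyclo[4.1.0]heptan-4-ol
Product: 17 (1S,2R,4S)-1-ethynyl-2,6,6-trimethylcyclohexane-1,2,4-triol (O3 and O6 cis, O5 trans to both)
Conditions: HClO4 (cat.), THF-H2O, 0 °C
Reagents that add atoms: water, O
Why: In the protonated epoxide the C5-O bond is the weaker one, because C5 is a plain tertiary centre while C6 carries the inductively destabilising ethynyl group and is flanked by quaternary C1. Water attacks C5 anti to the leaving oxygen (inversion at C5, retention at C6). This is also the trans-diaxial opening that leads directly to the chair with O3 equatorial.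

Step 15
Reactants: 17 (1S,2R,4S)-1-ethynyl-2,6,6-trimethylcyclohexane-1,2,4-triol
Product: 18 (1S,2R,4S)-4-(tert-butyldimethylsilyloxy)-1-ethynyl-2,6,6-trimethylcyclohexane-1,2-diol
Conditions: TBSCl, imidazole, DMF, 0 °C
Reagents that add atoms: tert-butyldimethylsilyl chloride, CC(C)(C)[Si](C)(C)Cl
Why: Only the secondary O3 is accessible to the bulky silyl chloride; the two hindered tertiary hydroxyls stay free and need no protection later.

Step 16
Reactants: 18 (1S,2R,4S)-4-(tert-butyldimethylsilyloxy)-1-ethynyl-2,6,6-trimethylcyclohexane-1,2-diol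
Product: 20 (1R,2R,4S)-4-(tert-butyldimethylsilyloxy)-1-[(E)-2-iodoethenyl]-2,6,6-trimethylcyclohexane-1,2-diol, via (E)-vinylstannane 19 (not isolated)
Conditions: Bu3SnH, PdCl2(PPh3)2 (cat.), THF, 0 °C; then I2, CH2Cl2, 0 °C
Reagents that add atoms: iodine, II; tributyltin hydride, CCCC[SnH](CCCC)CCCC (its tin is in 19 only)
Why: Palladium-catalysed syn hydrostannation places tin on the terminal C8, away from the crowded C6, and tolerates free hydroxyls. Iododestannylation proceeds with retention, so C7=C8 is E.

Step 17
Reactants: 20 (1R,2R,4S)-4-(tert-butyldimethylsilyloxy)-1-[(E)-2-iodoethenyl]-2,6,6-trimethylcyclohexane-1,2-diol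
Product: 21 ethyl (3E)-4-[(1R,2R,4S)-4-(tert-butyldimethylsilyloxy)-1,2-dihydroxy-2,6,6-trimethylcyclohexyl]but-3-enoate
Conditions: BrZnCH2CO2Et (excess), Pd(PPh3)4 (cat.), THF, 45 °C
Reagents that add atoms: (2-ethoxy-2-oxoethyl)zinc bromide, CCOC(=O)C[Zn]Br
Why: Negishi-type coupling of a Reformatsky reagent with an alkenyl iodide forms C8-C9 with retention of the E geometry and adds C9 and C19. The weakly basic zinc enolate should be quenched only slowly by the hindered tertiary hydroxyls, and the E alkene keeps O6 away from the ester.

Step 18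
Reactants: 21 ethyl (3E)-4-[(1R,2R,4S)-4-(tert-butyldimethylsilyloxy)-1,2-dihydroxy-2,6,6-trimethylcyclohexyl]but-3-enoate
Product: 22 (3E)-4-[(1R,2R,4S)-4-(tert-butyldimethylsilyloxy)-1,2-dihydroxy-2,6,6-trimethylcyclohexyl]but-3-enoic acid
Conditions: LiOH, THF-MeOH-H2O, 0 °C to rt; 1 M HCl to pH 4
Reagents that add atoms: lithium hydroxide, [Li+].[OH-]
Why: Saponification of an unhindered ethyl ester at low temperature should be faster than base-induced migration of C7=C8; the silyl ether is stable to hydroxide under these conditions.

Step 19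
Reactants: 22 (3E)-4-[(1R,2R,4S)-4-(tert-butyldimethylsilyloxy)-1,2-dihydroxy-2,6,6-trimethylcyclohexyl]but-3-enoic acid; 13 (4E,6E,8E,10E)-13-[(4R)-4-(tert-butyldimethylsilyloxy)-2,6,6-trimethylcyclohex-1-en-1-yl]-4,11-dimethyltrideca-4,6,8,10-tetraene-2,12-diynal
Product: 24 9,10-dihydro-10-hydroxy derivative of the 3,3'-bis-TBS ether of 27 (β-hydroxy-γ-(Z)-ylidene-butyrolactone, mixture of C9/C10 diastereomers), via β-hydroxy acid 23 (not isolated)
Conditions: 22, LDA (4.3 equiv), THF, -78 to -20 °C; 13, -78 °C; AcOH quench, extractive work-up; crude 23, Ag2CO3 (cat.), toluene, rt, dark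
Reagents that add atoms: none
Why: LDA converts 22 into its lithium dienediolate, while O5 and O6 ride along as alkoxides, which also blocks vinylogous loss of O6; the dienediolate adds through C9 to the aldehyde carbon C10 of 13, the known kinetic α-selective aldol addition of but-3-enoic acid dienediolates. α- over γ-attack is secured by the substrate, since the γ-carbon C7 is shielded by the fully substituted C6, and 1,2- over conjugate addition is secured by the hard lithium enolate at -78 °C. The crude 3-hydroxy-4-alkynoic acid 23 is then cycloisomerised by silver(I), the known silver-catalysed lactonisation of 4-alkynoic acids, which a propargylic C-O bond accelerates. The carboxylate attacks the silver-bound triple bond at C11 in a 5-exo-dig closure of the ring O-C19-C9-C10-C11; the sp3 atoms C9 and C10 of the tether favour this mode over 6-endo attack at C12. Anti addition of oxygen and silver, followed by protodemetalation with retention, puts O and C13 on the same side, which is the Z-C11=C12 bond. The new stereocentres C9 and C10 are not controlled and need not be, since both become sp2 in step 20. The hindered internal alkyne C7'≡C8' has no nucleophile within reach and should stay untouched.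

Step 20
Reactants: 24 9,10-dihydro-10-hydroxy derivative of the 3,3'-bis-TBS ether of 27
Product: 26 3,3'-bis(tert-butyldimethylsilyl) ether of 27, via C10 mesylate 25 (not isolated)
Conditions: MsCl, Et3N, CH2Cl2, -30 to 0 °C
Reagents that add atoms: methanesulfonyl chloride, CS(=O)(=O)Cl (its atoms are in 25 only and leave again)
Why: Only the secondary C10 hydroxyl is free and accessible. Its mesylate is β to the lactone carbonyl, and C9-H is both α-carbonyl and allylic, so E1cB elimination should follow at once, whichever diastereomer is present, and give the endocyclic C9=C10 bond, whose geometry is fixed by the ring.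

Step 21
Reactants: 26 3,3'-bis(tert-butyldimethylsilyl) ether of 27
Product: 27 target, (3S,5R,6R,3'R)-configured, all-E chain, Z-C11=C12
Conditions: TBAF, AcOH, THF, 0 °C to rt, argon, dark
Reagents that add atoms: none
Why: Acetic-acid-buffered fluoride removes both secondary silyl ethers near neutrality, which spares the enol lactone from base and the tertiary allylic C6-OH from acid; no stereocentre or alkene is involved.

## Compound list

1 | ketoisophorone (2,6,6-trimethylcyclohex-2-ene-1,4-dione) | CC1=CC(=O)CC(C)(C)C1=O | starting material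
2 | (6R)-levodione, (6R)-2,2,6-trimethylcyclohexane-1,4-dione | O=C1C(C)(C)CC(=O)C[C@H]1C | intermediate
3 | (4R,6R)-4-hydroxy-2,2,6-trimethylcyclohexan-1-one | O=C1C(C)(C)C[C@H](O)C[C@H]1C | intermediate
4 | (4R,6R)-4-(tert-butyldimethylsilyloxy)-2,2,6-trimethylcyclohexan-1-one | O=C1C(C)(C)C[C@H](O[Si](C)(C)C(C)(C)C)C[C@H]1C | intermediate
5 | (4R)-4-(tert-butyldimethylsilyloxy)-2,6,6-trimethylcyclohex-1-en-1-yl trifluoromethanesulfonate | CC1=C(OS(=O)(=O)C(F)(F)F)C(C)(C)C[C@H](O[Si](C)(C)C(C)(C)C)C1 | intermediate
6 | (2E)-3-methylpent-2-en-4-yn-1-ol | C#C/C(C)=C/CO | starting material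
7 | C15 enynol, (2E)-5-[(4R)-4-(TBSO)-2,6,6-trimethylcyclohex-1-en-1-yl]-3-methylpent-2-en-4-yn-1-ol | CC1=C(C#C/C(C)=C/CO)C(C)(C)C[C@H](O[Si](C)(C)C(C)(C)C)C1 | intermediate
8 | C15 enynal | CC1=C(C#C/C(C)=C/C=O)C(C)(C)C[C@H](O[Si](C)(C)C(C)(C)C)C1 | intermediate
9 | C16 (E,E)-dienyl iodide (iodine on C14') | CC1=C(C#C/C(C)=C/C=C/I)C(C)(C)C[C@H](O[Si](C)(C)C(C)(C)C)C1 | intermediate
10 | (2E)-3-methylpent-2-en-4-ynal | C#C/C(C)=C/C=O | intermediate
11 | 2-[(1E,3E)-4-methylhexa-1,3-dien-5-yn-1-yl]-4,4,5,5-tetramethyl-1,3,2-dioxaborolane | C#C/C(C)=C/C=C/B1OC(C)(C)C(C)(C)O1 | intermediate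
12 | C23 all-E tetraenediyne with terminal C11-H alkyne | CC1=C(C#C/C(C)=C/C=C/C=C/C=C(C)/C#C)C(C)(C)C[C@H](O[Si](C)(C)C(C)(C)C)C1 | intermediate
13 | C24 all-E tetraenediynal (C10 aldehyde) | CC1=C(C#C/C(C)=C/C=C/C=C/C=C(C)/C#CC=O)C(C)(C)C[C@H](O[Si](C)(C)C(C)(C)C)C1 | intermediate
14 | TMS-capped, TBS-protected C11 enyne | CC1=C(C#C[Si](C)(C)C)C(C)(C)C[C@H](O[Si](C)(C)C(C)(C)C)C1 | intermediate
15 | (1R)-4-ethynyl-3,5,5-trimethylcyclohex-3-en-1-ol | CC1=C(C#C)C(C)(C)C[C@H](O)C1 | intermediate
16 | (1S,4S,6S)-1-ethynyl-2,2,6-trimethyl-7-oxabicyclo[4.1.0]heptan-4-ol (epoxide cis to OH) | C#C[C@]12O[C@@]1(C)C[C@@H](O)CC2(C)C | intermediate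
17 | (1S,2R,4S)-1-ethynyl-2,6,6-trimethylcyclohexane-1,2,4-triol | C#C[C@@]1(O)C(C)(C)C[C@H](O)C[C@@]1(C)O | intermediate
18 | (1S,2R,4S)-4-(TBSO)-1-ethynyl-2,6,6-trimethylcyclohexane-1,2-diol | C#C[C@@]1(O)C(C)(C)C[C@H](O[Si](C)(C)C(C)(C)C)C[C@@]1(C)O | intermediate
19 | (1R,2R,4S)-4-(TBSO)-2,6,6-trimethyl-1-[(E)-2-(tributylstannyl)ethenyl]cyclohexane-1,2-diol | CCCC[Sn](CCCC)(CCCC)/C=C/[C@@]1(O)C(C)(C)C[C@H](O[Si](C)(C)C(C)(C)C)C[C@@]1(C)O | intermediate
20 | (1R,2R,4S)-4-(TBSO)-1-[(E)-2-iodoethenyl]-2,6,6-trimethylcyclohexane-1,2-diol | I/C=C/[C@@]1(O)C(C)(C)C[C@H](O[Si](C)(C)C(C)(C)C)C[C@@]1(C)O | intermediate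
21 | ethyl (3E)-4-[(1R,2R,4S)-4-(TBSO)-1,2-dihydroxy-2,6,6-trimethylcyclohexyl]but-3-enoate | CCOC(=O)C/C=C/[C@@]1(O)C(C)(C)C[C@H](O[Si](C)(C)C(C)(C)C)C[C@@]1(C)O | intermediate
22 | (3E)-4-[(1R,2R,4S)-4-(TBSO)-1,2-dihydroxy-2,6,6-trimethylcyclohexyl]but-3-enoic acid | OC(=O)C/C=C/[C@@]1(O)C(C)(C)C[C@H](O[Si](C)(C)C(C)(C)C)C[C@@]1(C)O | intermediate
23 | aldol adduct, 10-hydroxy-11,12-didehydro seco acid (C9/C10 unassigned) | CC1=C(C#C/C(C)=C/C=C/C=C/C=C(C)/C#CC(O)C(/C=C/[C@@]2(O)C(C)(C)C[C@H](O[Si](C)(C)C(C)(C)C)C[C@@]2(C)O)C(=O)O)C(C)(C)C[C@H](O[Si](C)(C)C(C)(C)C)C1 | intermediate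
24 | β-hydroxy-γ-(Z)-ylidene-butyrolactone (C9/C10 unassigned) | CC1=C(C#C/C(C)=C/C=C/C=C/C=C(C)/C=C2C(O)C(/C=C/[C@@]3(O)C(C)(C)C[C@H](O[Si](C)(C)C(C)(C)C)C[C@@]3(C)O)C(=O)O/2)C(C)(C)C[C@H](O[Si](C)(C)C(C)(C)C)C1 | intermediate
25 | C10 methanesulfonate of 24 | CC1=C(C#C/C(C)=C/C=C/C=C/C=C(C)/C=C2C(OS(C)(=O)=O)C(/C=C/[C@@]3(O)C(C)(C)C[C@H](O[Si](C)(C)C(C)(C)C)C[C@@]3(C)O)C(=O)O/2)C(C)(C)C[C@H](O[Si](C)(C)C(C)(C)C)C1 | intermediate
26 | 3,3'-bis(tert-butyldimethylsilyl) ether of the target | CC1=C(C#C/C(C)=C/C=C/C=C/C=C(C)/C=C2C=C(/C=C/[C@@]3(O)C(C)(C)C[C@H](O[Si](C)(C)C(C)(C)C)C[C@@]3(C)O)C(=O)O/2)C(C)(C)C[C@H](O[Si](C)(C)C(C)(C)C)C1 | intermediate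
27 | CNP0163979.1, (3S,5R,6R,3'R) | CC1=C(C#C/C(C)=C/C=C/C=C/C=C(C)/C=C2C=C(/C=C/[C@@]3(O)C(C)(C)C[C@H](O)C[C@@]3(C)O)C(=O)O/2)C(C)(C)C[C@H](O)C1 | target

## Count and risks

Total step count: 21. Longest linear sequence: 14 steps (1, 2, 3, then 11 to 21).

**Step 19 (key step).**
- What may go wrong: formation of the tetralithiated species may be incomplete, or it may be poorly soluble. Proton transfer or retro-aldol cleavage may occur on work-up. In the silver step, 6-endo closure or Meyer–Schuster-type rearrangement of the propargylic alcohol may compete, because the polyenyl group makes C12 electron-rich.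
- Fallback: it sets out from 12 and from 19, which is isolated after the hydrostannation of step 16 instead of being iodinated. Bromine is added anti to propiolic acid to give (E)-2,3-dibromoacrylic acid F1. Pd/Cu-catalysed coupling of 12 at the β-bromide of F1, with lactonisation in the same flask, gives the (Z)-3-bromo-5-ylidenebutenolide F2. Stille coupling of F2 with 19 forms C8–C9 and comes back to the route at 26.

**Step 14.**
- What may go wrong: after ionisation at C5, loss of a proton (giving allylic alcohols) or a 1,2-shift (ring contraction) may outrun capture by water, because the cation is tertiary and crowded.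

**Step 9.**
- What may go wrong: copper-free alkynylation of the iodide by the free terminal alkyne, protodeboronation, or erosion of geometry during a slow coupling.
- Fallback: it sets out from 8 and 6 and forms C15=C15' by olefination instead of C14'–C15' by coupling. Wittig reaction of 8 with (triphenylphosphoranylidene)acetaldehyde gives the C17 dienal F3. Zinc-iodide-mediated Arbuzov reaction of 6 with triethyl phosphite gives the allylic phosphonate F4. E-selective Horner–Wadsworth–Emmons reaction of F4 (two equivalents of LiHMDS) with F3 comes back to the route at 12.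

**Step 17.**
- What may go wrong: protonation of the zinc enolate by the hydroxyls, sluggish coupling next to the crowded C6, or migration of C7=C8 into conjugation.
- Fallback: it sets out from 18 and makes C7=C8 instead of C8–C9. Lindlar semi-hydrogenation gives the vinyl carbinol F5. Cross metathesis of F5 with ethyl but-3-enoate (a second-generation ruthenium catalyst) comes back to the route at 21.

## Further compounds

F1 | step 19 | (E)-2,3-dibromoacrylic acid | Br/C=C(/Br)C(=O)O
F2 | step 19 | (Z)-3-bromo-5-ylidenebutenolide carrying the complete C12–C7' chain and the TBS-protected enyne ring | CC1=C(C#C/C(C)=C/C=C/C=C/C=C(C)/C=C2C=C(Br)C(=O)O/2)C(C)(C)C[C@H](O[Si](C)(C)C(C)(C)C)C1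
F3 | step 9 | C17 (2E,4E)-dienynal | CC1=C(C#C/C(C)=C/C=C/C=O)C(C)(C)C[C@H](O[Si](C)(C)C(C)(C)C)C1
F4 | step 9 | diethyl [(2E)-3-methylpent-2-en-4-yn-1-yl]phosphonate | C#C/C(C)=C/CP(=O)(OCC)OCC
F5 | step 17 | (1R,2R,4S)-4-(TBSO)-1-ethenyl-2,6,6-trimethylcyclohexane-1,2-diol | C=C[C@@]1(O)C(C)(C)C[C@H](O[Si](C)(C)C(C)(C)C)C[C@@]1(C)O
A1 | alternative 1 | (5Z)-3-bromo-5-(iodomethylidene)furan-2(5H)-one | I/C=C1C=C(Br)C(=O)O/1
A2 | alternative 1 | all-E C13 tributylstannane of the enyne half | CC1=C(C#C/C(C)=C/C=C/C=C/C=C(C)/[Sn](CCCC)(CCCC)CCCC)C(C)(C)C[C@H](O[Si](C)(C)C(C)(C)C)C1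
A3 | alternative 2 | (Z)-3-iodo-2-[(E)-2-(ring)ethenyl]acrylic acid (iodine cis to CO2H) | I/C=C(/C=C/[C@@]1(O)C(C)(C)C[C@H](O[Si](C)(C)C(C)(C)C)C[C@@]1(C)O)C(=O)O
A4 | alternative 3 | 3-[(E)-2-(ring)ethenyl]furan-2(5H)-one | O=C1OCC=C1/C=C/[C@@]2(O)C(C)(C)C[C@H](O[Si](C)(C)C(C)(C)C)C[C@@]2(C)O
A5 | alternative 3 | C22 all-E polyenynal (C12 aldehyde) | CC1=C(C#C/C(C)=C/C=C/C=C/C=C(C)/C=O)C(C)(C)C[C@H](O[Si](C)(C)C(C)(C)C)C1
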